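**Plan**

- Retrosynthesis (benzofuran numbering of the target): cut the O–Si bond that masks the pendant phenol, then the lactone bond O1–C7a together with the C7a–H and C3–H bonds removed by oxidation, which opens the benzofuran-2,6-dione to diarylacetic acid 12. Then cut the C3–aryl bond to the pendant ring, the C3–C3a bond (glyoxylic acid), one O–CH3 bond and the two aryl–phenyl bonds, back to veratrole.
- Forward: ring A (the terphenyl core) is assembled in steps 1–3, the C2–C3 acetic acid unit and the pendant ring are attached at C3a in steps 4–6, the five-membered lactone (the only ring formed) closes in step 7, and the silyl group is removed in step 8.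
- Enabling feature: C7a is the β-carbon of the C6=O/C7=C7a enone and C3 is para to O6 through C3a. Oxidising a 4-hydroxydiarylacetic acid that still has C7a–H to its para-quinone methide therefore puts the carboxyl oxygen within five-ring reach of an unsubstituted electrophilic ring carbon, so O1 comes from the acid and never has to be carried as a phenol.
- Stereochemistry: the target has no stereocentre. C3 is a racemic sp3 centre in 8, 10, 11, 12 and 14 and becomes sp2 in step 7; the C3=C3a bond lies inside the lactone ring, so no alkene geometry has to be set in the product.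

Key step: step 7

Remark: SMILES of the racemic compounds are written without stereodescriptors. The pendant phenol is carried as a tert-butyldimethylsilyl (TBS) ether through the oxidation, because it can be installed by steric discrimination and removed without base.

**Step 1**
Reactants: 1 veratrole
Product: 3 1,4-diiodo-2,3-dimethoxybenzene, via 3,6-dilithioveratrole 2 (not isolated)
Conditions: n-BuLi (2.6 equiv), TMEDA (2.6 equiv), Et2O–hexane, 0 °C → rt, 24 h; then I2 (3.0 equiv), THF, −78 °C → rt; aq. Na2S2O3 wash
Reagents that add atoms: iodine, II
Why: Each methoxy group directs one ortho-lithiation (directed ortho-metalation), so the dianion carries lithium at C3 and C6 only, and iodinolysis of both C–Li bonds fixes the 1,4-dihalo-2,3-dioxygenated pattern that electrophilic halogenation of veratrole (which goes to C4/C5) cannot give.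

**Step 2**
Reactants: 3 1,4-diiodo-2,3-dimethoxybenzene; 4 phenylboronic acid (2.6 equiv)
Product: 5 2,3-dimethoxy-1,4-diphenylbenzene
Conditions: Pd(PPh3)4 (5 mol %), K2CO3 (2 M aq.), toluene–EtOH, 90 °C
Reagents that add atoms: none
Why: Twofold Suzuki–Miyaura coupling of an aryl diiodide in which each C–I bond has a single ortho substituent is routine with zerovalent palladium and leaves the methyl ethers untouched.

**Step 3**
Reactants: 5 2,3-dimethoxy-1,4-diphenylbenzene
Product: 6 2-methoxy-3,6-diphenylphenol
Conditions: NaSEt (2.0 equiv), DMF, 130 °C; then 1 M HCl
Reagents that add atoms: none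
Why: SN2 demethylation by a thiolate stops after one methyl group because the phenoxide formed makes loss of the neighbouring methyl (which would give a catechol dianion) much slower, and the twofold symmetry of 5 means either methoxy group gives the same phenol.

**Step 4**
Reactants: 6 2-methoxy-3,6-diphenylphenol; 7 glyoxylic acid (50% aq., 2.0 equiv)
Product: 8 rac-2-hydroxy-2-(4-hydroxy-3-methoxy-2,5-diphenylphenyl)acetic acid
Conditions: NaOH (4.5 equiv), H2O–1,4-dioxane, 40 °C, 48 h; then 2 M HCl to pH 1
Reagents that add atoms: none
Why: The phenoxide of 6 adds through its para carbon to the aldehyde of glyoxylate (base-mediated para-hydroxyalkylation of a phenol, the reaction used to make 4-hydroxymandelic acids), and since the two ortho positions carry methoxy and phenyl the only activated C–H is the one para to oxygen, which becomes C3a of the target.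

**Step 5**
Reactants: 8 rac-2-hydroxy-2-(4-hydroxy-3-methoxy-2,5-diphenylphenyl)acetic acid; 9 phenol (20 equiv, melt)
Product: 10 rac-2-(4-hydroxyphenyl)-2-(4-hydroxy-3-methoxy-2,5-diphenylphenyl)acetic acid
Conditions: MsOH (0.2 equiv), neat phenol, 50 °C; then extraction of the acid into aq. NaHCO3 and re-acidification
Reagents that add atoms: none
Why: Acid ionises the benzylic hydroxyl para to the ring A phenol to a para-hydroxybenzylic cation that is trapped at the para position of phenol with loss of water (Friedel–Crafts alkylation), the large excess of phenol outrunning closure onto the neighbouring phenyl ring, while the minor ortho adduct lactonises to a neutral benzofuranone that stays behind in the bicarbonate extraction.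

**Step 6**
Reactants: 10 rac-2-(4-hydroxyphenyl)-2-(4-hydroxy-3-methoxy-2,5-diphenylphenyl)acetic acid
Product: 12 rac-2-[4-(tert-butyldimethylsilyloxy)phenyl]-2-(4-hydroxy-3-methoxy-2,5-diphenylphenyl)acetic acid, via silyl ester 11 (not isolated)
Conditions: TBSCl (2.2 equiv), imidazole (4.5 equiv), DMF, 0 °C, 2 h; then 10% aq. citric acid–THF, rt, 30 min
Reagents that add atoms: tert-butyldimethylsilyl chloride, CC(C)(C)[Si](C)(C)Cl
Why: Silylation with TBSCl/imidazole depends strongly on steric access, so the unhindered pendant phenol and the carboxyl group should react while the ring A phenol, flanked by methoxy and a twisted phenyl and hydrogen-bonded to the methoxy oxygen, should not, and the silyl ester of 11 is hydrolysed by mild aqueous acid that leaves the aryl silyl ether intact.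

**Step 7**
Reactants: 12 rac-2-[4-(tert-butyldimethylsilyloxy)phenyl]-2-(4-hydroxy-3-methoxy-2,5-diphenylphenyl)acetic acid
Product: 15 3-[4-(tert-butyldimethylsilyloxy)phenyl]-5-methoxy-4,7-diphenyl-1-benzofuran-2,6-dione, via quinone methide acid 13 (not isolated), via 6-hydroxybenzofuranone 14 (not isolated)
Conditions: DDQ (2.2 equiv, in two portions), 4 Å molecular sieves, anhydrous 1,4-dioxane, argon, rt → 40 °C
Reagents that add atoms: none
Why: Proposed new method: DDQ should abstract hydride from the doubly benzylic C3–H para to the C6 phenol to give para-quinone methide 13, whose carboxyl oxygen (syn to C7a in the E isomer; the geometric isomers should equilibrate through the O-protonated benzylic cation formed with the acidic hydroquinone by-product) adds to C7a, the β-carbon of the C6=O/C7=C7a enone, and the adduct tautomerises through its C7a–H, which is γ to the lactone carbonyl, to aromatic lactone 14, from which the second equivalent of DDQ removes the C3 hydride to give 15. The closest known reactions are DDQ dehydrogenation of 4-hydroxydiarylmethanes to para-quinone methides, lactonisation of a carboxyl group onto a quinone generated by oxidation (as with dihydroxyphenylacetic acids), and dehydrogenation of 3-aryl-6-hydroxybenzofuran-2(3H)-ones to their quinone methides; the tandem starting from a C7a–H acid is untested. The lactone ring closes 5-exo-trig onto the C7=C7a bond, and no stereocentre is created because the racemic C3 of 12 becomes sp2. The step needs C–O formation at C7a only: attack at C3 would give an α-lactone, C4 carries phenyl and belongs to the methoxy-substituted and less electrophilic enone so that addition there is reversible and cannot aromatise, and the silyl ether keeps the pendant ring from becoming quinoid. Anhydrous, base-free conditions are chosen so that water does not add to C3 and the un-ionised acid does not fragment by oxidative decarboxylation.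

**Step 8**
Reactants: 15 3-[4-(tert-butyldimethylsilyloxy)phenyl]-5-methoxy-4,7-diphenyl-1-benzofuran-2,6-dione
Product: 16 3-(4-hydroxyphenyl)-5-methoxy-4,7-diphenyl-1-benzofuran-2,6-dione (target)
Conditions: HF·pyridine, THF, 0 °C → rt (polypropylene vessel)
Reagents that add atoms: none
Why: Fluoride-driven Si–O cleavage under acidic, non-basic conditions (standard aryl silyl ether deprotection) should free the pendant phenol without exposing the enol lactone and the quinone methide to a nucleophilic base.

**Compound list**

1 | veratrole (1,2-dimethoxybenzene) | COc1ccccc1OC | starting material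
2 | 3,6-dilithio-1,2-dimethoxybenzene (3,6-dilithioveratrole) | COc1c([Li])ccc([Li])c1OC | intermediate
3 | 1,4-diiodo-2,3-dimethoxybenzene | COc1c(I)ccc(I)c1OC | intermediate
4 | phenylboronic acid | OB(O)c1ccccc1 | starting material
5 | 2,3-dimethoxy-1,4-diphenylbenzene | COc1c(-c2ccccc2)ccc(-c2ccccc2)c1OC | intermediate
6 | 2-methoxy-3,6-diphenylphenol | COc1c(O)c(-c2ccccc2)ccc1-c1ccccc1 | intermediate
7 | glyoxylic acid | O=CC(=O)O | starting material
8 | rac-2-hydroxy-2-(4-hydroxy-3-methoxy-2,5-diphenylphenyl)acetic acid | OC(C(=O)O)c1cc(-c2ccccc2)c(O)c(OC)c1-c1ccccc1 | intermediate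
9 | phenol | Oc1ccccc1 | starting material
10 | rac-2-(4-hydroxyphenyl)-2-(4-hydroxy-3-methoxy-2,5-diphenylphenyl)acetic acid | OC(=O)C(c1ccc(O)cc1)c1cc(-c2ccccc2)c(O)c(OC)c1-c1ccccc1 | intermediate
11 | tert-butyldimethylsilyl rac-2-[4-(tert-butyldimethylsilyloxy)phenyl]-2-(4-hydroxy-3-methoxy-2,5-diphenylphenyl)acetate (silyl ester) | CC(C)(C)[Si](C)(C)OC(=O)C(c1ccc(O[Si](C)(C)C(C)(C)C)cc1)c1cc(-c2ccccc2)c(O)c(OC)c1-c1ccccc1 | intermediate
12 | rac-2-[4-(tert-butyldimethylsilyloxy)phenyl]-2-(4-hydroxy-3-methoxy-2,5-diphenylphenyl)acetic acid | OC(=O)C(c1ccc(O[Si](C)(C)C(C)(C)C)cc1)c1cc(-c2ccccc2)c(O)c(OC)c1-c1ccccc1 | intermediate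
13 | (E)-2-[4-(tert-butyldimethylsilyloxy)phenyl]-2-(3-methoxy-4-oxo-2,5-diphenylcyclohexa-2,5-dien-1-ylidene)acetic acid (quinone methide acid, carboxyl syn to C7a–H) | O=C1C(OC)=C(c2ccccc2)/C(=C(/C(=O)O)c2ccc(O[Si](C)(C)C(C)(C)C)cc2)C=C1c1ccccc1 | intermediate
14 | rac-3-[4-(tert-butyldimethylsilyloxy)phenyl]-6-hydroxy-5-methoxy-4,7-diphenyl-1-benzofuran-2(3H)-one | COc1c(O)c(-c2ccccc2)c2OC(=O)C(c3ccc(O[Si](C)(C)C(C)(C)C)cc3)c2c1-c1ccccc1 | intermediate
15 | 3-[4-(tert-butyldimethylsilyloxy)phenyl]-5-methoxy-4,7-diphenyl-1-benzofuran-2,6-dione | COC1=C(c2ccccc2)C2=C(c3ccc(O[Si](C)(C)C(C)(C)C)cc3)C(=O)OC2=C(c2ccccc2)C1=O | intermediate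
16 | 3-(4-hydroxyphenyl)-5-methoxy-4,7-diphenyl-1-benzofuran-2,6-dione | COC1=C(c2ccccc2)C2=C(c3ccc(O)cc3)C(=O)OC2=C(c2ccccc2)C1=O | target

**Step count**

Total steps: 8. Longest linear sequence: 8 steps (1 → 16; phenylboronic acid, glyoxylic acid and phenol are purchased).

**Steps most likely to fail**

1. Step 7 (oxidative lactonisation). After hydride abstraction the quinone methide may be intercepted at C3 by adventitious nucleophiles, may lose CO2 oxidatively, or may close onto the C4 phenyl ring before the carboxyl group adds to C7a. The fallback uses known chemistry with O1 preinstalled and sets out from 6.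
   - Oxidation of 6 with (KSO3)2NO (potassium nitrosodisulfonate, aq. KH2PO4–acetone; Teuber oxidation) should give 2-methoxy-3,6-diphenyl-1,4-benzoquinone F1.
   - Thiele–Winter acetoxylation (Ac2O, cat. H2SO4) at its only free ring position should give 5-methoxy-3,6-diphenylbenzene-1,2,4-triyl triacetate F2.
   - Acid-catalysed methanolysis under argon (HCl, MeOH, 50 °C) should give 5-methoxy-3,6-diphenylbenzene-1,2,4-triol F3. After removal of the acidic methanol it is oxidised with FeCl3 (aq. MeCN, rt) to 2-hydroxy-5-methoxy-3,6-diphenyl-1,4-benzoquinone F4. Base is avoided here so that the vinylogous methyl ester of the quinone is not hydrolysed.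
   - Perkin-type condensation of F4 with commercial (4-acetoxyphenyl)acetic acid (Ac2O, NaOAc, 120 °C) should give 4-(5-methoxy-2,6-dioxo-4,7-diphenyl-2,6-dihydro-1-benzofuran-3-yl)phenyl acetate F5. The arylacetic carbon condenses with the quinone carbonyl next to the hydroxyl, the acid lactonises onto that hydroxyl, and only this regiochemistry can close a lactone.
   - Acidic methanolysis (HCl, MeOH–CH2Cl2, rt) removes the acetate and the sequence comes back to the route at target 16.

2. Step 6 (selective silylation). The rate difference between the two phenols may be too small, so that the ring A hydroxyl is silylated as well or the pendant one is left partly free. The fallback sets out from 8 and lets the protecting group arrive with the nucleophile. The cation from 8 (p-TsOH·H2O cat., 1,1,1,3,3,3-hexafluoropropan-2-ol, rt) is trapped by commercial tert-butyldimethyl(phenoxy)silane (10 equiv, recoverable) in a Friedel–Crafts alkylation; the bulky silyloxy group directs attack to its para position. No phenol has to be differentiated, compounds 10 and 11 are bypassed, and the sequence comes back to the route at 12.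

3. Step 4 (hydroxyalkylation with glyoxylate). Addition of the hindered, poorly water-soluble phenoxide to glyoxylate may be slow or reversible, so that Cannizzaro disproportionation of glyoxylate takes over. The fallback sets out from 6 and reverses the roles of the partners. Phenol 6 (used in excess and recovered from the neutral fraction) is alkylated at its position para to OH with commercial 4-hydroxymandelic acid (added slowly; MsOH cat., AcOH, 50 °C). The cation of this acid has no neighbouring aryl ring to cyclise onto, and the position para to OH should be favoured over the one para to the methoxy group, which is flanked on both sides and twisted out of conjugation. Compound 8 is bypassed and the sequence comes back to the route at 10.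

**Further compounds**

F1 | step 7 | 2-methoxy-3,6-diphenyl-1,4-benzoquinone | COC1=C(c2ccccc2)C(=O)C=C(c2ccccc2)C1=O
F2 | step 7 | 5-methoxy-3,6-diphenylbenzene-1,2,4-triyl triacetate | COc1c(OC(C)=O)c(-c2ccccc2)c(OC(C)=O)c(OC(C)=O)c1-c1ccccc1
F3 | step 7 | 5-methoxy-3,6-diphenylbenzene-1,2,4-triol | COc1c(O)c(-c2ccccc2)c(O)c(O)c1-c1ccccc1
F4 | step 7 | 2-hydroxy-5-methoxy-3,6-diphenyl-1,4-benzoquinone | COC1=C(c2ccccc2)C(=O)C(O)=C(c2ccccc2)C1=O
F5 | step 7 | 4-(5-methoxy-2,6-dioxo-4,7-diphenyl-2,6-dihydro-1-benzofuran-3-yl)phenyl acetate | COC1=C(c2ccccc2)C2=C(c3ccc(OC(C)=O)cc3)C(=O)OC2=C(c2ccccc2)C1=O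
F0 | step 6 | none | none
F0 | step 4 | none | none
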